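In a one-step world the starting material lost would reappear as target. But in the spring run 60.2 % had gone by 15.0 h while target stood at 17.1 %, so I took the missing part as a reversible pool.

the same everywhere: reagent in the second phase 19.9 mM
- spring: starting material 28 mM; run made earlier
- flask: starting material 19 mM; time 2.0 d; volume of the second phase over the first 1.0

spring run (percent of the starting material charged)

| time / h | target / % | starting material / % |
|---|---|---|
| 3.00 | 3.8 | 65.9 |
| 6.00 | 7.9 | 52.3 |
| 8.00 | 11.6 | 49.7 |
| 12.0 | 14.9 | 41.9 |
| 15.0 | 17.1 | 39.8 |

(each reading ± 1 percentage point)

- amounts and yields of target count product in the second phase too
- in the second phase: reagent in the second phase, product in the second phase; everything else is in the first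
- charges count per volume of the first phase; a concentration in a rate is the amount of a species over the volume of its own phase; every rate counts per litre of the first phase
- the numbers in the tables scatter by 1 percentage point (one standard deviation)
- the earlier runs hold the two phases in the same ratio of volumes as the flask asked about
- what has gone from starting material into another species counts as reacted, even if it can come back

* amount of target and product in the second phase together at 2.0 d, in percent of the starting material charged
* part of the starting material charged that has reacted at 2.0 d

From 8.00 h to 15.0 h, the target slope of the spring run over the mean starting material gave a pseudo-first-order constant of 0.0176 h⁻¹, as a reading. Taking one reagent per target as my assumption, c(reagent in the second phase) over c(starting material) gave 105 % for the flask, the reagent ceiling: the share of the charged starting material that the reagent charge could turn into target. The same ratio for the spring run was 71.1 %, and its target reading of 17.1 % stood well below that. The flask's ceiling lay higher, so I carried the spring percentages over.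

Holding starting material at 39.8 % from 15.0 h to 2.0 d gave y of 40.2 %. That hold was the weak link, since the pool shrinks too. Starting material was 48.0 % of the pool, so I let it fall to 30.1 %. Its mean gave y of 37.4 % and cv of 69.9 %, the numbers I committed to. The forecast gave 40 % and 72 %, higher in y than mine, holding that target “forms from starting material rather than from the reservoir”.

The flask gave 31.6 % and 74.7 %.

    reagent in the reaction phase ⇌ reagent in the second phase, rate k1*([reagent in the reaction phase] - [reagent in the second phase]/K1) per volume of the first phase (partition coefficient = 6.30, kL = 0.0100 min⁻¹)
    starting material + reagent in the reaction phase → target (k = 0.370 L mol⁻¹ min⁻¹)
    target ⇌ product in the second phase, rate k3*([target] - [product in the second phase]/K3) per volume of the first phase (partition coefficient = 30.0, kL = 0.00990 min⁻¹)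
    target → decomposed product (k = 0.00420 min⁻¹)
    2 reagent in the reaction phase → homo dimer (k = 0.220 L mol⁻¹ min⁻¹)
    reagent in the reaction phase + target → over-reaction product (k = 0.110 L mol⁻¹ min⁻¹)
    starting material ⇌ dormant form (K = 0.800, k = 0.00270 min⁻¹)

At 2.00 d the flask's target and decomposed product together came to 52.5 %, under its ceiling of 105 %, and reagent in the second phase stood at 33.3 % of its own charge. The neighbour charged with 48 mM had a ceiling of 41.5 %, since its reagent charge lay below its starting material, which made the reagent the limiting reagent by charge. At 2.00 d that neighbour held 19.8 % of target and 13.5 % of decomposed product, together 33.3 %, under that ceiling, and its reagent in the second phase stood at 13.6 % of its own charge.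

(The numbers in the tables stem from a simulated flask for substances that don't exist; the scatter is artificial.)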